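**Plan**

1. Locants (biogenetic): the carbinol carbon is C14; the 14‑membered ring is C1–C14, with C1 and C13 as the two CH2 neighbours of C14, C2=C3 (Z), C6=C7 and C10=C11 (E); the side chain is C15(H)Me–C20H2OH.
2. Enabling feature: ring atoms C1–C12 are an intact (2Z,6E)‑farnesyl chain bridged only by C13–C14. C13 lies between the carbinol carbon C14 and C12, the allylic CH2 of the C10=C11 alkene, so a C13 carbanion (held by a temporary sulfonyl group next to the C14 oxide) can close the ring by SN2 at allylic C12.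
3. Cuts, in retrosynthetic order: O–Si and C13–S (helpers), ring bond C12–C13, C13–S again (from the epoxide C13–O–C14), C15–C16 (epoxy‑alcohol opening), C14=C15 (Wittig), C1–C14 (ylide alkylation).
4. Forward: farnesyl bromide + ylide (C1–C14), Wittig (C14=C15), asymmetric epoxidation, side chain on (C15–C16), terminal epoxide, sulfone, C12 oxidation and bromide, then the only ring is closed last; desulfonylation and desilylation finish.
5. Stereochemistry: C14 from Sharpless epoxidation (D‑(−)‑tartrate) of an E‑allylic alcohol; C15 from that E geometry plus SN2 inversion in the epoxide opening; 2Z/6E from farnesol; 10E and 18E from E‑selective SeO2 oxidations, carried through SN2 steps.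

Key step: step 13

Remark: (2Z,6E)‑farnesol is taken as purchasable as the single geometrical isomer.

**Step 1**
Reactants: 1 (2Z,6E)-farnesol
Product: 2 (2Z,6E)-farnesyl bromide
Conditions: PBr3 (0.4 equiv), Et2O, −10 °C
Reagents that add atoms: phosphorus tribromide, BrP(Br)Br
Why: SN2-type bromination of a primary allylic alcohol with PBr3; at −10 °C it should proceed without allylic transposition or loss of the 2Z geometry.

**Step 2**
Reactants: 2 (2Z,6E)-farnesyl bromide; 3 ethyl (triphenyl-λ5-phosphanylidene)acetate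
Product: 5 ethyl (4Z,8E)-5,9,13-trimethyl-2-(triphenyl-λ5-phosphanylidene)tetradeca-4,8,12-trienoate, via C-alkylated phosphonium bromide 4 (not isolated)
Conditions: 3 (1.1 equiv), CHCl3, 50 °C; then 1 M aq NaOH, CH2Cl2, 0 °C
Reagents that add atoms: none
Why: C‑alkylation of a stabilised phosphorus ylide by the primary allylic bromide (SN2 at C1, 2Z kept), then deprotonation of the phosphonium salt, should give the α‑substituted stabilised ylide; no stereocentre is formed.

**Step 3**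
Reactants: 5 α-farnesyl ylide; 6 acetaldehyde
Product: 7 ethyl (2E)-2-[(2Z,6E)-3,7,11-trimethyldodeca-2,6,10-trien-1-yl]but-2-enoate
Conditions: MeCHO (5 equiv), CH2Cl2, sealed tube, 40 °C
Reagents that add atoms: none
Why: Wittig olefination with an α‑substituted stabilised ylide should place the C15 methyl trans to the ester (E), i.e. cis to the farnesyl CH2 (C1).

**Step 4**
Reactants: 7 (E)-enoate
Product: 8 (2E)-2-[(2Z,6E)-3,7,11-trimethyldodeca-2,6,10-trien-1-yl]but-2-en-1-ol
Conditions: DIBAL-H (2.5 equiv), CH2Cl2, −78 °C; Rochelle salt work-up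
Reagents that add atoms: none
Why: DIBAL‑H 1,2‑reduction of the conjugated ester to the allylic alcohol leaves the alkene geometry and the isolated alkenes untouched.

**Step 5**
Reactants: 8 (E)-allylic alcohol
Product: 9 [(2R,3R)-3-methyl-2-[(2Z,6E)-3,7,11-trimethyldodeca-2,6,10-trien-1-yl]oxiran-2-yl]methanol
Conditions: Ti(OiPr)4 (10 mol%), D-(−)-diethyl tartrate (12 mol%), t-BuOOH, 4 Å MS, CH2Cl2, −20 °C
Reagents that add atoms: tert-butyl hydroperoxide, CC(C)(C)OO
Why: Sharpless asymmetric epoxidation of an (E)-2,3-disubstituted allylic alcohol; D‑(−)‑tartrate should give the (2R,3R)-epoxide, which fixes C14, and the hydroxyl‑directed catalyst ignores the three isolated alkenes.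

**Step 6**
Reactants: 10 5-bromo-2-methylpent-2-ene
Product: 11 (2E)-5-bromo-2-methylpent-2-en-1-ol
Conditions: SeO2 (0.4 equiv), t-BuOOH, salicylic acid (cat.), CH2Cl2, rt
Reagents that add atoms: tert-butyl hydroperoxide, CC(C)(C)OO; selenium dioxide (catalytic oxygen carrier), O=[Se]=O
Why: SeO2‑catalysed allylic oxidation (ene reaction then [2,3]-shift) should hydroxylate the (E)-methyl group and so set the 18E geometry of the side chain.

**Step 7**
Reactants: 11 (2E)-5-bromo-2-methylpent-2-en-1-ol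
Product: 12 {[(2E)-5-bromo-2-methylpent-2-en-1-yl]oxy}(tert-butyl)diphenylsilane
Conditions: TBDPSCl, imidazole, CH2Cl2, 0 °C → rt
Reagents that add atoms: tert-butyl(chloro)diphenylsilane, CC(C)(C)[Si](Cl)(c1ccccc1)c1ccccc1
Why: Standard silylation of a primary allylic alcohol; the TBDPS ether should survive Grignard formation, strong base, SeO2 and sodium amalgam.

**Step 8**
Reactants: 9 (2R,3R)-epoxy alcohol; 12 silyl-protected bromide
Product: 14 (2S,3R,6E)-8-[(tert-butyldiphenylsilyl)oxy]-3,7-dimethyl-2-[(2Z,6E)-3,7,11-trimethyldodeca-2,6,10-trien-1-yl]oct-6-ene-1,2-diol, via Grignard reagent 13 (not isolated)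
Conditions: 12, Mg, THF, rt (3 equiv of 13); CuI (10 mol%), THF, −30 °C; then 9, −30 → 0 °C; aq NH4Cl
Reagents that add atoms: none
Why: Copper‑catalysed Grignard opening of a 2,3‑epoxy alcohol; C14 is quaternary, so SN2 attack should occur only at C15 with inversion, which sets C15 as R and leaves the C14–O bond (14S) intact.

**Step 9**
Reactants: 14 diol
Product: 16 (2S)-2-[(2R,5E)-7-[(tert-butyldiphenylsilyl)oxy]-6-methylhept-5-en-2-yl]-2-[(2Z,6E)-3,7,11-trimethyldodeca-2,6,10-trien-1-yl]oxirane, via primary tosylate 15 (not isolated)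
Conditions: NaH (2.5 equiv), N-tosylimidazole (1.05 equiv), THF, 0 °C → rt
Reagents that add atoms: none
Why: Selective sulfonylation of the primary alkoxide and 3‑exo‑tet displacement by the tertiary alkoxide should give the 2,2‑disubstituted epoxide; no bond to C14 or C15 is broken, so both stereocentres are kept.

**Step 10**
Reactants: 16 epoxide
Product: 17 (2S,3R,6E)-8-[(tert-butyldiphenylsilyl)oxy]-3,7-dimethyl-1-(phenylsulfonyl)-2-[(2Z,6E)-3,7,11-trimethyldodeca-2,6,10-trien-1-yl]oct-6-en-2-ol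
Conditions: PhSO2Na (3 equiv), NaH2PO4 (2 equiv), DMF–H2O (10:1), 80 °C
Reagents that add atoms: sodium benzenesulfinate, [Na+].[O-]S(=O)c1ccccc1
Why: SN2 opening of the epoxide at its CH2 terminus (C13) by the sulfur of the ambident sulfinate should give the β‑hydroxy sulfone and free the C14 carbinol; the buffer protects the product from base‑induced retro‑addition.

**Step 11**
Reactants: 17 β-hydroxy sulfone
Product: 18 (2S,3R,6E)-8-[(tert-butyldiphenylsilyl)oxy]-2-[(2Z,6E,10E)-12-hydroxy-3,7,11-trimethyldodeca-2,6,10-trien-1-yl]-3,7-dimethyl-1-(phenylsulfonyl)oct-6-en-2-ol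
Conditions: SeO2 (0.5 equiv), t-BuOOH (3 equiv), salicylic acid (10 mol%), CH2Cl2, 0 °C → rt, run to partial conversion with recycling of 17
Reagents that add atoms: tert-butyl hydroperoxide, CC(C)(C)OO; selenium dioxide (catalytic oxygen carrier), O=[Se]=O
Why: SeO2‑catalysed allylic oxidation should prefer the terminal gem‑dimethyl alkene and its (E)-methyl group (C12), giving the 10E allylic alcohol; the internal alkenes react more slowly and C18=C19 is deactivated by its allylic oxygen.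

**Step 12**
Reactants: 18 allylic alcohol
Product: 19 (2S,3R,6E)-2-[(2Z,6E,10E)-12-bromo-3,7,11-trimethyldodeca-2,6,10-trien-1-yl]-8-[(tert-butyldiphenylsilyl)oxy]-3,7-dimethyl-1-(phenylsulfonyl)oct-6-en-2-ol
Conditions: CBr4, PPh3, 2,6-lutidine, CH2Cl2, −20 → 0 °C
Reagents that add atoms: carbon tetrabromide, BrC(Br)(Br)Br
Why: Appel bromination converts the primary allylic alcohol by SN2 without transposition; the hindered tertiary alcohol should not react.

**Step 13**
Reactants: 19 bromo β-hydroxy sulfone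
Product: 20 (1S,3Z,7E,11E)-1-[(2R,5E)-7-[(tert-butyldiphenylsilyl)oxy]-6-methylhept-5-en-2-yl]-4,8,12-trimethyl-14-(phenylsulfonyl)cyclotetradeca-3,7,11-trien-1-ol (both C14 epimers)
Conditions: 19 (2 mM in THF–DMPU 10:1), LDA (2.3 equiv) added at −78 °C, then −78 → −30 °C over 6 h; AcOH quench at −40 °C
Reagents that add atoms: none
Why: LDA removes the hydroxyl proton and one C13–H, and the resulting β‑oxido α‑sulfonyl carbanion displaces bromide at the primary allylic carbon C12 in an intramolecular SN2 reaction that forms the C12–C13 bond. The closest known reaction type is the intramolecular alkylation of sulfone‑stabilised carbanions by allylic halides, the classical way to close 14‑membered terpenoid carbocycles. The ring closes in the 14‑exo‑tet mode. The only new stereocentre is the sulfonyl‑bearing C13, formed without control and erased in step 14; C14 (quaternary) and C15 (not acidic) cannot epimerise. The step needs cyclisation to outrun intermolecular alkylation, C‑ over O‑alkylation and SN2 over SN2′: high dilution and the three rigid trisubstituted alkenes between C1 and C12 favour ring closure, the carbanion is far more nucleophilic than the hindered tertiary lithium alkoxide, and SN2′ would require attack at the substituted C10 to give a 12‑membered ring. Because bromide is displaced without allylic shift, the 10E geometry from step 11 is carried into the ring, and low temperature plus full conversion to the dianion suppress retro‑addition of the β‑oxido sulfone.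

**Step 14**
Reactants: 20 macrocyclic sulfone
Product: 21 (1S,3Z,7E,11E)-1-[(2R,5E)-7-[(tert-butyldiphenylsilyl)oxy]-6-methylhept-5-en-2-yl]-4,8,12-trimethylcyclotetradeca-3,7,11-trien-1-ol
Conditions: 6% Na(Hg), Na2HPO4, MeOH–THF, −20 °C
Reagents that add atoms: none
Why: Reductive desulfonylation by electron transfer from sodium amalgam; the sulfone is not allylic, so no alkene can migrate, the free β‑hydroxyl is too poor a leaving group for Julia‑type elimination at −20 °C, and both C13 epimers converge to one product.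

**Step 15**
Reactants: 21 silyl ether of the target
Product: 22 (1S,3Z,7E,11E)-1-[(2R,5E)-7-hydroxy-6-methylhept-5-en-2-yl]-4,8,12-trimethylcyclotetradeca-3,7,11-trien-1-ol
Conditions: TBAF, THF, 0 °C → rt
Reagents that add atoms: none
Why: Fluoride‑mediated cleavage of the silyl ether releases the primary allylic alcohol without touching the tertiary homoallylic carbinol or the alkenes.

**Compound list**

1 | (2Z,6E)-3,7,11-trimethyldodeca-2,6,10-trien-1-ol, (2Z,6E)-farnesol | OC/C=C(C)\CC/C=C(C)/CCC=C(C)C | starting material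
2 | (2Z,6E)-1-bromo-3,7,11-trimethyldodeca-2,6,10-triene | BrC/C=C(C)\CC/C=C(C)/CCC=C(C)C | intermediate
3 | ethyl (triphenyl-λ5-phosphanylidene)acetate | CCOC(=O)C=P(c1ccccc1)(c1ccccc1)c1ccccc1 | starting material
4 | [(4Z,8E)-1-ethoxy-5,9,13-trimethyl-1-oxotetradeca-4,8,12-trien-2-yl]triphenylphosphonium bromide (racemic at C2) | CCOC(=O)C(C/C=C(C)\CC/C=C(C)/CCC=C(C)C)[P+](c1ccccc1)(c1ccccc1)c1ccccc1.[Br-] | intermediate (not isolated)
5 | ethyl (4Z,8E)-5,9,13-trimethyl-2-(triphenyl-λ5-phosphanylidene)tetradeca-4,8,12-trienoate | CCOC(=O)C(C/C=C(C)\CC/C=C(C)/CCC=C(C)C)=P(c1ccccc1)(c1ccccc1)c1ccccc1 | intermediate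
6 | acetaldehyde | CC=O | starting material
7 | ethyl (2E)-2-[(2Z,6E)-3,7,11-trimethyldodeca-2,6,10-trien-1-yl]but-2-enoate | C/C=C(\C/C=C(C)\CC/C=C(C)/CCC=C(C)C)C(=O)OCC | intermediate
8 | (2E)-2-[(2Z,6E)-3,7,11-trimethyldodeca-2,6,10-trien-1-yl]but-2-en-1-ol | C/C=C(\C/C=C(C)\CC/C=C(C)/CCC=C(C)C)CO | intermediate
9 | [(2R,3R)-3-methyl-2-[(2Z,6E)-3,7,11-trimethyldodeca-2,6,10-trien-1-yl]oxiran-2-yl]methanol | C[C@H]1O[C@@]1(CO)C/C=C(C)\CC/C=C(C)/CCC=C(C)C | intermediate
10 | 5-bromo-2-methylpent-2-ene | CC(C)=CCCBr | starting material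
11 | (2E)-5-bromo-2-methylpent-2-en-1-ol | OC/C(C)=C/CCBr | intermediate
12 | {[(2E)-5-bromo-2-methylpent-2-en-1-yl]oxy}(tert-butyl)diphenylsilane | BrCC/C=C(\C)CO[Si](c1ccccc1)(c1ccccc1)C(C)(C)C | intermediate
13 | {(3E)-5-[(tert-butyldiphenylsilyl)oxy]-4-methylpent-3-en-1-yl}magnesium bromide | Br[Mg]CC/C=C(\C)CO[Si](c1ccccc1)(c1ccccc1)C(C)(C)C | intermediate (not isolated)
14 | (2S,3R,6E)-8-[(tert-butyldiphenylsilyl)oxy]-3,7-dimethyl-2-[(2Z,6E)-3,7,11-trimethyldodeca-2,6,10-trien-1-yl]oct-6-ene-1,2-diol | OC[C@](O)(C/C=C(C)\CC/C=C(C)/CCC=C(C)C)[C@H](C)CC/C=C(\C)CO[Si](c1ccccc1)(c1ccccc1)C(C)(C)C | intermediate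
15 | (2S,3R,6E)-8-[(tert-butyldiphenylsilyl)oxy]-2-hydroxy-3,7-dimethyl-2-[(2Z,6E)-3,7,11-trimethyldodeca-2,6,10-trien-1-yl]oct-6-en-1-yl 4-methylbenzenesulfonate | Cc1ccc(cc1)S(=O)(=O)OC[C@](O)(C/C=C(C)\CC/C=C(C)/CCC=C(C)C)[C@H](C)CC/C=C(\C)CO[Si](c2ccccc2)(c2ccccc2)C(C)(C)C | intermediate (not isolated)
16 | (2S)-2-[(2R,5E)-7-[(tert-butyldiphenylsilyl)oxy]-6-methylhept-5-en-2-yl]-2-[(2Z,6E)-3,7,11-trimethyldodeca-2,6,10-trien-1-yl]oxirane | C1O[C@@]1(C/C=C(C)\CC/C=C(C)/CCC=C(C)C)[C@H](C)CC/C=C(\C)CO[Si](c2ccccc2)(c2ccccc2)C(C)(C)C | intermediate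
17 | (2S,3R,6E)-8-[(tert-butyldiphenylsilyl)oxy]-3,7-dimethyl-1-(phenylsulfonyl)-2-[(2Z,6E)-3,7,11-trimethyldodeca-2,6,10-trien-1-yl]oct-6-en-2-ol | O=S(=O)(C[C@](O)(C/C=C(C)\CC/C=C(C)/CCC=C(C)C)[C@H](C)CC/C=C(\C)CO[Si](c1ccccc1)(c1ccccc1)C(C)(C)C)c1ccccc1 | intermediate
18 | (2S,3R,6E)-8-[(tert-butyldiphenylsilyl)oxy]-2-[(2Z,6E,10E)-12-hydroxy-3,7,11-trimethyldodeca-2,6,10-trien-1-yl]-3,7-dimethyl-1-(phenylsulfonyl)oct-6-en-2-ol | O=S(=O)(C[C@](O)(C/C=C(C)\CC/C=C(C)/CC/C=C(\C)CO)[C@H](C)CC/C=C(\C)CO[Si](c1ccccc1)(c1ccccc1)C(C)(C)C)c1ccccc1 | intermediate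
19 | (2S,3R,6E)-2-[(2Z,6E,10E)-12-bromo-3,7,11-trimethyldodeca-2,6,10-trien-1-yl]-8-[(tert-butyldiphenylsilyl)oxy]-3,7-dimethyl-1-(phenylsulfonyl)oct-6-en-2-ol | O=S(=O)(C[C@](O)(C/C=C(C)\CC/C=C(C)/CC/C=C(\C)CBr)[C@H](C)CC/C=C(\C)CO[Si](c1ccccc1)(c1ccccc1)C(C)(C)C)c1ccccc1 | intermediate
20 | (1S,3Z,7E,11E)-1-[(2R,5E)-7-[(tert-butyldiphenylsilyl)oxy]-6-methylhept-5-en-2-yl]-4,8,12-trimethyl-14-(phenylsulfonyl)cyclotetradeca-3,7,11-trien-1-ol (both epimers at C14 of the ring) | C/C1=C/C[C@](O)([C@H](C)CC/C=C(\C)CO[Si](c2ccccc2)(c2ccccc2)C(C)(C)C)C(S(=O)(=O)c2ccccc2)C/C(C)=C/CC/C(C)=C/CC1 | intermediate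
21 | (1S,3Z,7E,11E)-1-[(2R,5E)-7-[(tert-butyldiphenylsilyl)oxy]-6-methylhept-5-en-2-yl]-4,8,12-trimethylcyclotetradeca-3,7,11-trien-1-ol | C/C1=C/C[C@](O)([C@H](C)CC/C=C(\C)CO[Si](c2ccccc2)(c2ccccc2)C(C)(C)C)CC/C(C)=C/CC/C(C)=C/CC1 | intermediate
22 | (1S,3Z,7E,11E)-1-[(2R,5E)-7-hydroxy-6-methylhept-5-en-2-yl]-4,8,12-trimethylcyclotetradeca-3,7,11-trien-1-ol | C/C1=C/C[C@](O)([C@H](C)CC/C=C(\C)CO)CC/C(C)=C/CC/C(C)=C/CC1 | target

**Totals and risks**

Total step count: 15. Longest linear sequence: 13 steps (from 1 through steps 1–5 and 8–15).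

Most likely to fail, with one fallback each:

1. Step 13 (ring closure). What may go wrong: intermolecular alkylation outrunning cyclisation (oligomerisation), base‑induced elimination at the allylic bromide, O‑alkylation by the tertiary alkoxide, or retro‑addition of the β‑oxido sulfone. Fallback, reversing the polarity of the same ring bond, sets out from 16 and returns at 21. Cross‑metathesis of the terminal isopropylidene group of 16 with methacrolein (second‑generation Ru NHC catalyst, CH2Cl2, 40 °C) should give the (E)-enal epoxide F1. Luche reduction (NaBH4, CeCl3, MeOH) gives the allylic alcohol epoxide F2. CBr4/PPh3 gives the allylic bromide epoxide F3, and PhSO2Na in DMF the allylic sulfone epoxide F4. LiHMDS (THF, high dilution, −78 → 0 °C) deprotonates the more acidic allylic sulfone at C12, and the carbanion opens the epoxide at its CH2 (C13) to give the macrocyclic 12‑sulfonyl carbinol F5. PdCl2(dppp)/LiBHEt3 then removes the sulfonyl group to give 21; an alkene‑position isomer from hydride delivery to the other allyl terminus would have to be separated.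

2. Step 11 (late allylic oxidation). What may go wrong: poor site selectivity, with oxidation at the two internal trisubstituted alkenes, and over‑oxidation to the enal. Fallback sets out from 17 and returns at 18. Cross‑metathesis of 17 with methacrolein (same Ru catalyst) acts only on the terminal isopropylidene group and should give the (E)-enal sulfone F6. Luche reduction of F6 gives 18.

3. Step 8 (copper‑catalysed Grignard opening). What may go wrong: slow SN2 attack at the hindered C15, with competing halohydrin formation, elimination, or Payne rearrangement followed by attack at C13. Fallback, in which the alkene substituent and the nucleophile exchange roles, sets out from 12 (and uses 2) and returns at 14. Alkylation of the dianion of prop‑2‑yn‑1‑ol with 12 gives the alkynol F7. Pd‑catalysed syn‑hydrostannation (Bu3SnH) gives the (E)-2‑stannyl allylic alcohol F8. Stille coupling with bromide 2 gives the (Z)-allylic alcohol F9, with the side chain cis to CH2OH. Sharpless epoxidation with D‑(−)‑diethyl tartrate gives the (2R,3S)-epoxy alcohol F10. MeMgBr with catalytic CuI then delivers the small methyl nucleophile at C15 with inversion to give 14.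

**Further compounds**

F1 | step 13 | (2E,6E,10Z)-12-{(2S)-2-[(2R,5E)-7-[(tert-butyldiphenylsilyl)oxy]-6-methylhept-5-en-2-yl]oxiran-2-yl}-2,6,10-trimethyldodeca-2,6,10-trienal | C1O[C@@]1(C/C=C(C)\CC/C=C(C)/CC/C=C(\C)C=O)[C@H](C)CC/C=C(\C)CO[Si](c2ccccc2)(c2ccccc2)C(C)(C)C
F2 | step 13 | (2E,6E,10Z)-12-{(2S)-2-[(2R,5E)-7-[(tert-butyldiphenylsilyl)oxy]-6-methylhept-5-en-2-yl]oxiran-2-yl}-2,6,10-trimethyldodeca-2,6,10-trien-1-ol | C1O[C@@]1(C/C=C(C)\CC/C=C(C)/CC/C=C(\C)CO)[C@H](C)CC/C=C(\C)CO[Si](c2ccccc2)(c2ccccc2)C(C)(C)C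
F3 | step 13 | (2S)-2-[(2Z,6E,10E)-12-bromo-3,7,11-trimethyldodeca-2,6,10-trien-1-yl]-2-[(2R,5E)-7-[(tert-butyldiphenylsilyl)oxy]-6-methylhept-5-en-2-yl]oxirane | C1O[C@@]1(C/C=C(C)\CC/C=C(C)/CC/C=C(\C)CBr)[C@H](C)CC/C=C(\C)CO[Si](c2ccccc2)(c2ccccc2)C(C)(C)C
F4 | step 13 | (2S)-2-[(2R,5E)-7-[(tert-butyldiphenylsilyl)oxy]-6-methylhept-5-en-2-yl]-2-[(2Z,6E,10E)-3,7,11-trimethyl-12-(phenylsulfonyl)dodeca-2,6,10-trien-1-yl]oxirane | C1O[C@@]1(C/C=C(C)\CC/C=C(C)/CC/C=C(\C)CS(=O)(=O)c2ccccc2)[C@H](C)CC/C=C(\C)CO[Si](c3ccccc3)(c3ccccc3)C(C)(C)C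
F5 | step 13 | (1R,3Z,7E,11E)-1-[(2R,5E)-7-[(tert-butyldiphenylsilyl)oxy]-6-methylhept-5-en-2-yl]-4,8,12-trimethyl-13-(phenylsulfonyl)cyclotetradeca-3,7,11-trien-1-ol (both epimers at C13 of the ring) | C/C1=C/C[C@](O)([C@H](C)CC/C=C(\C)CO[Si](c2ccccc2)(c2ccccc2)C(C)(C)C)CC(S(=O)(=O)c2ccccc2)/C(C)=C/CC/C(C)=C/CC1
F6 | step 11 | (2E,6E,10Z)-12-[(2S,3R,6E)-8-[(tert-butyldiphenylsilyl)oxy]-2-hydroxy-3,7-dimethyl-1-(phenylsulfonyl)oct-6-en-2-yl]-2,6,10-trimethyldodeca-2,6,10-trienal | O=S(=O)(C[C@](O)(C/C=C(C)\CC/C=C(C)/CC/C=C(\C)C=O)[C@H](C)CC/C=C(\C)CO[Si](c1ccccc1)(c1ccccc1)C(C)(C)C)c1ccccc1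
F7 | step 8 | (6E)-8-[(tert-butyldiphenylsilyl)oxy]-7-methyloct-6-en-2-yn-1-ol | OCC#CCC/C=C(\C)CO[Si](c1ccccc1)(c1ccccc1)C(C)(C)C
F8 | step 8 | (2E,6E)-8-[(tert-butyldiphenylsilyl)oxy]-7-methyl-2-(tributylstannyl)octa-2,6-dien-1-ol | OC/C(=C\CC/C=C(\C)CO[Si](c1ccccc1)(c1ccccc1)C(C)(C)C)[Sn](CCCC)(CCCC)CCCC
F9 | step 8 | (2Z,6E)-8-[(tert-butyldiphenylsilyl)oxy]-7-methyl-2-[(2Z,6E)-3,7,11-trimethyldodeca-2,6,10-trien-1-yl]octa-2,6-dien-1-ol | OC/C(C/C=C(C)\CC/C=C(C)/CCC=C(C)C)=C\CC/C=C(\C)CO[Si](c1ccccc1)(c1ccccc1)C(C)(C)C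
F10 | step 8 | [(2R,3S)-3-[(3E)-5-[(tert-butyldiphenylsilyl)oxy]-4-methylpent-3-en-1-yl]-2-[(2Z,6E)-3,7,11-trimethyldodeca-2,6,10-trien-1-yl]oxiran-2-yl]methanol | OC[C@@]1(C/C=C(C)\CC/C=C(C)/CCC=C(C)C)O[C@H]1CC/C=C(\C)CO[Si](c2ccccc2)(c2ccccc2)C(C)(C)C
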